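**Retrosynthetic overview**
- The target is reached by removing two aryl bromides that serve only as positional blocks on the resorcinol-derived ring.
- The dibromo dihydrobenzofuran comes from one oxidative [3+2] union of oxyresveratrol with 4,6-dibromo-dihydroresveratrol. The C3–C3a bond forms first (stilbene C8 to resorcinol C2), then the O1–C2 bond by phenol addition to the resulting p-quinone methide. Both stereocentres arise here, under a chiral iron phosphate.
- 4,6-Dibromo-dihydroresveratrol comes from dihydroresveratrol and bromine.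
- Only the dihydrofuran ring is built; all four benzene rings are bought.

**Assumptions**
- Oxyresveratrol and dihydroresveratrol are bought as catalogue compounds.
- The sense of induction of the catalyst in step 2 cannot be predicted; it is checked on the first run (chiral HPLC, ECD).

**Step 1**
Reactants: 1 dihydroresveratrol, 5-[2-(4-hydroxyphenyl)ethyl]benzene-1,3-diol
Product: 2 4,6-dibromo-5-[2-(4-hydroxyphenyl)ethyl]benzene-1,3-diol
Conditions: Br2 (2.0 equiv), CH2Cl2–Et2O (3:1), −78 to −20 °C
Reagents that add atoms: bromine, BrBr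
Why: Electrophilic aromatic bromination, in which the resorcinol ring is far more activated than the p-alkylphenol ring and its two positions para to an OH (C4, C6) react first, leaving C2 between the hydroxyls as the only free resorcinol carbon (the dihalo blocking tactic known for 5-alkylresorcinols); no stereocentre is formed.

**Step 2**
Reactants: 2 4,6-dibromo-5-[2-(4-hydroxyphenyl)ethyl]benzene-1,3-diol (3 equiv); 3 oxyresveratrol, 4-[(E)-2-(3,5-dihydroxyphenyl)ethenyl]benzene-1,3-diol (added over 6 h)
Product: 5 (2S,3S)-5,7-dibromo-2-(2,4-dihydroxyphenyl)-3-(3,5-dihydroxyphenyl)-6-[2-(4-hydroxyphenyl)ethyl]-2,3-dihydro-1-benzofuran-4-ol, via p-quinone methide 4 (not isolated)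
Conditions: Fe(III) tris[3,3′-diaryl-BINOL phosphate] (10 mol %; ligand enantiomer chosen for the 2S,3S adduct), t-BuOOt-Bu (1.5 equiv), HFIP–ClCH2CH2Cl (1:1), 0 °C to rt
Reagents that add atoms: none
Why: Proposed new method: the stilbene phenol 3 has the lowest oxidation potential and is oxidised on iron to a ligated phenoxyl (quinone methide) radical, whose C8 is attacked by the ortho carbon C2 of iron-bound resorcinolate 2 (its only free ring position), a second electron transfer gives p-quinone methide 4, and a flanking phenol closes by 5-exo oxa-1,6-addition to the thermodynamically favoured trans ring, so that C3 is set by the chiral phosphate ligands around iron in the C–C bond formation and C2 by substrate control (trans to the C3 aryl), the closest known reaction types being the iron-phosphate-catalysed enantioselective oxidative cross-coupling of phenols in HFIP (radical–anion coupling) and the biomimetic oxidative [3+2] dimerisation of 4-hydroxystilbenes to trans-2,3-diaryl-2,3-dihydrobenzofurans.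

**Step 3**
Reactants: 5 (2S,3S)-5,7-dibromo-2-(2,4-dihydroxyphenyl)-3-(3,5-dihydroxyphenyl)-6-[2-(4-hydroxyphenyl)ethyl]-2,3-dihydro-1-benzofuran-4-ol
Product: 6 (2S,3S)-2-(2,4-dihydroxyphenyl)-3-(3,5-dihydroxyphenyl)-6-[2-(4-hydroxyphenyl)ethyl]-2,3-dihydro-1-benzofuran-4-ol
Conditions: H2 (1 atm), 10% Pd/C, Et3N (2.5 equiv), MeOH–EtOAc, rt, stopped at full conversion
Reagents that add atoms: none
Why: Pd-catalysed hydrogenolysis (hydrodehalogenation) of the two aryl C–Br bonds, which the amine accelerates while it tempers the catalyst against hydrogenolysis of the benzylic C2–O bond; no stereocentre is touched.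

**Compound list**
1 | dihydroresveratrol, 5-[2-(4-hydroxyphenyl)ethyl]benzene-1,3-diol | Oc1ccc(CCc2cc(O)cc(O)c2)cc1 | starting material
2 | 4,6-dibromo-5-[2-(4-hydroxyphenyl)ethyl]benzene-1,3-diol | Oc1ccc(CCc2c(Br)c(O)cc(O)c2Br)cc1 | intermediate
3 | oxyresveratrol, 4-[(E)-2-(3,5-dihydroxyphenyl)ethenyl]benzene-1,3-diol | Oc1ccc(/C=C/c2cc(O)cc(O)c2)c(O)c1 | starting material
4 | p-quinone methide formed in the flask in step 2, 4-[(2S)-2-{3,5-dibromo-2,6-dihydroxy-4-[2-(4-hydroxyphenyl)ethyl]phenyl}-2-(3,5-dihydroxyphenyl)ethylidene]-3-hydroxycyclohexa-2,5-dien-1-one (exocyclic C=C geometry left open) | O=C1C=CC(=C[C@H](c2c(O)c(Br)c(CCc3ccc(O)cc3)c(Br)c2O)c2cc(O)cc(O)c2)C(O)=C1 | intermediate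
5 | (2S,3S)-5,7-dibromo-2-(2,4-dihydroxyphenyl)-3-(3,5-dihydroxyphenyl)-6-[2-(4-hydroxyphenyl)ethyl]-2,3-dihydro-1-benzofuran-4-ol (trans) | Oc1ccc(CCc2c(Br)c(O)c3c(c2Br)O[C@H](c2ccc(O)cc2O)[C@H]3c2cc(O)cc(O)c2)cc1 | intermediate
6 | (2S,3S)-2-(2,4-dihydroxyphenyl)-3-(3,5-dihydroxyphenyl)-6-[2-(4-hydroxyphenyl)ethyl]-2,3-dihydro-1-benzofuran-4-ol (trans) | Oc1ccc(CCc2cc(O)c3c(c2)O[C@H](c2ccc(O)cc2O)[C@H]3c2cc(O)cc(O)c2)cc1 | target

**Totals**
Total step count: 3. Longest linear sequence: 3 (1 → 2 → 5 → 6; 3 enters in step 2).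

**Steps most likely to fail, most risky first**

Step 2. Homocoupling of 3, oxidative cyclisation of 3 through its 2-OH to a 2-arylbenzofuran, O- instead of C-attack by 2, or low enantioselectivity can each defeat the catalytic asymmetric coupling. The fallback gives up catalyst control and sets out from 2 and 3. Compound 3 is oxidised in the presence of excess 2 with an achiral stoichiometric one-electron oxidant (FeCl3·6H2O in HFIP–CH2Cl2, or anodic oxidation in HFIP). This passes through both antipodes of the quinone methide, 4 and its (R)-enantiomer F1, and gives the racemic trans adduct, that is 5 together with its (2R,3R)-enantiomer F2. Preparative chiral SFC on an amylose carbamate phase then separates the two; F2 is discarded and the route is rejoined at 5.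

Step 3. Pd–H may open the benzylic C2–O bond, and the base may erode the stereocentres through reversible ring opening. The fallback sets out from 5 and acetylates all six phenols (Ac2O, pyridine, DMAP) to the hexaacetate F3, which can no longer open to a quinone methide. Both bromines are then removed by a radical chain reduction without palladium (Bu3SnH, AIBN, toluene, 90 °C) to give the hexaacetate F4. Cleavage of the acetates (catalytic K2CO3, MeOH, 0 °C) returns to the route at 6.

Step 1. Bromination may not stop cleanly at the 4,6-dibromide (attack at C2 or on the phenol ring). The fallback drops the blocking groups and sets out from 1, which is coupled directly with 3 under the catalyst of step 2 (enantiomer again chosen for 2S,3S). The debrominated quinone methide F5 closes to 6, where the route is rejoined, so step 3 is no longer needed. The price is the regioisomeric adduct F6 from attack through C4/C6 of 1, which has to be removed by reverse-phase chromatography.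

**Further compounds**
F1 | step 2 | (R)-enantiomer of quinone methide 4 | O=C1C=CC(=C[C@@H](c2c(O)c(Br)c(CCc3ccc(O)cc3)c(Br)c2O)c2cc(O)cc(O)c2)C(O)=C1
F2 | step 2 | (2R,3R)-enantiomer of 5 | Oc1ccc(CCc2c(Br)c(O)c3c(c2Br)O[C@@H](c2ccc(O)cc2O)[C@@H]3c2cc(O)cc(O)c2)cc1
F3 | step 3 | hexaacetate of 5, (2S,3S) | CC(=O)Oc1ccc(CCc2c(Br)c(OC(C)=O)c3c(c2Br)O[C@H](c2ccc(OC(C)=O)cc2OC(C)=O)[C@H]3c2cc(OC(C)=O)cc(OC(C)=O)c2)cc1
F4 | step 3 | hexaacetate of 6, (2S,3S) | CC(=O)Oc1ccc(CCc2cc(OC(C)=O)c3c(c2)O[C@H](c2ccc(OC(C)=O)cc2OC(C)=O)[C@H]3c2cc(OC(C)=O)cc(OC(C)=O)c2)cc1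
F5 | step 1 | debrominated (S)-p-quinone methide, 4-[(2S)-2-{2,6-dihydroxy-4-[2-(4-hydroxyphenyl)ethyl]phenyl}-2-(3,5-dihydroxyphenyl)ethylidene]-3-hydroxycyclohexa-2,5-dien-1-one | O=C1C=CC(=C[C@H](c2c(O)cc(CCc3ccc(O)cc3)cc2O)c2cc(O)cc(O)c2)C(O)=C1
F6 | step 1 | regioisomeric by-product, (2S,3S)-2-(2,4-dihydroxyphenyl)-3-(3,5-dihydroxyphenyl)-4-[2-(4-hydroxyphenyl)ethyl]-2,3-dihydro-1-benzofuran-6-ol | Oc1ccc(CCc2cc(O)cc3O[C@H](c4ccc(O)cc4O)[C@@H](c4cc(O)cc(O)c4)c23)cc1
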